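The charge does not change between these flasks: 0.022 M of starting material and 0.500 equiv of second substrate. So at one temperature I compare them by a single ratio, the debt. This is second substrate charged per catalyst charged, the turnovers each catalyst owes if second substrate is spent before target appears.

| flask | starting material | second substrate | precatalyst | temperature | remark | time |
|---|---|---|---|---|---|---|
| winter | 0.022 M | 0.50 equiv | 0.0092 mol% | 15 °C | run made earlier |  |
| summer | 0.022 M | 0.50 equiv | 0.13 mol% | 26 °C | run made earlier |  |
| oak | 0.022 M | 0.500 equiv | 0.15 mol% | 20 °C |  | 6.0 d |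
| ash | 0.022 M | 0.500 equiv | 0.08 mol% | 20 °C |  | 6.0 d |
| cedar | 0.022 M | 0.500 equiv | 0.012 mol% | 20 °C |  | 6.0 d |
| larch | 0.022 M | 0.500 equiv | 0.025 mol% | 20 °C |  | 6.0 d |
| alder | 0.022 M | 0.500 equiv | 0.05 mol% | 20 °C |  | 6.0 d |
| maple | 0.022 M | 0.500 equiv | 0.2 mol% | 20 °C |  | 6.0 d |

- winter (time / d: target / %): 0.625: 0; 1.25: 0; 1.67: 0; 2.50: 0; 3.00: 0; 4.00: 0.1
- summer (time / d: target / %): 0.333: 0.9; 0.500: 1.8; 0.833: 10.7; 1.25: 34.3; 1.67: 54.5; 3.00: 87.4; 4.00: 95.0

(standard deviation of a reading: 0.3 percentage points)

* all flasks from highest to lowest amount of target, in percent of the starting material charged, at 6.0 d (oak / ash / cedar / larch / alder / maple)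
* the amount of target, in percent of the starting material charged of the flask you put first, at 6.0 d
* the amount of target, in percent of the starting material charged of the flask you put last, at 6.0 d



The summer run waits, rises and then decays, and I read the wait as a debt being paid. Its debt is 385. I get a pace two ways, assuming second substrate is paid at about the speed of starting material. The tail between 3.00 d and 4.00 d decays at 0.924 d⁻¹, which per catalyst is 711 d⁻¹. Run back, that tail meets zero at 0.759 d, and debt over lag gives 507 d⁻¹. The lag is reckoned from that same tail, so both paces rest on the same two readings and neither checks the other; they part by a factor of 1.40. I suspect the lag way cheats: it bills any waiting at the start to the debt. So I keep the tail.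

The forecast gives maple > oak > ash > alder > larch > cedar, with 98.9% first (range 96.5% to 99.8%) and 0.9% last (range 0.2% to 3%). It says: “The order follows loading, assuming no deactivation”. It puts the cost of going from 26 °C to 20 °C at 1.6.

I borrow that factor. My running pace at 20 °C, turnovers per catalyst per day, is 444 d⁻¹. In 6.0 d a catalyst then pays 2670. Cedar owes 4170, more than that, and needs 9.38 d. Larch owes 2000, less than that. Maple owes 250, less than cedar. Debt falls as loading rises, so the ranking needs no clock, and I expect cedar to stay low.

The simulation gives maple > oak > ash > alder > larch > cedar, with 97.0% in maple and 1.59% in cedar.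

    second substrate + free enzyme ⇌ complex B (K = 3300 M⁻¹, k = 3.66 × 10⁵ M⁻¹ h⁻¹, Ea = 37.0 kJ mol⁻¹, ΔH = −28.0 kJ mol⁻¹)
    complex A → free enzyme + target (k = 30.0 h⁻¹, Ea = 93.0 kJ mol⁻¹)
    free enzyme → unfolded enzyme (k = 0.00106 h⁻¹, Ea = 264 kJ mol⁻¹)
    complex B → free enzyme + second product (k = 29.7 h⁻¹, Ea = 87.0 kJ mol⁻¹)
    starting material + free enzyme ⇌ complex A (K = 31.2 M⁻¹, k = 7.67 × 10⁵ M⁻¹ h⁻¹, Ea = 47.0 kJ mol⁻¹, ΔH = 9.00 kJ mol⁻¹)
    precatalyst → free enzyme (k = 0.0334 h⁻¹, Ea = 96.0 kJ mol⁻¹)
    (constants at 20 °C)

At the start of maple, the equilibrium constant times concentration is 36 for second substrate against 0.69 for starting material. In cedar at 6.00 d, complex B, the resting state, holds 80.7% of the catalyst and complex A 7.17%, with 26.5% of the second substrate left, so cedar has paid 3060 of its debt against my 2670.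

Cedar's neighbour with 0.200 equiv owes 1670, which my pace clears in 3.75 d, within 6.0 d. It ends with 0.0924% of its second substrate left and 8.12% target.

The earlier runs and the new flask are calculated with constants of no real substance; scatter was added.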